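The easy step is to count nucleophile, in units of the electrophile charged.

| setting | amber | flask |
|---|---|---|
| electrophile | 0.30 M | 0.30 M |
| free base | 0.30 M | 0.300 M |
| protonated nucleophile | 0.36 M | 0.360 M |
| remark | the very flask that is asked about, followed so far |  |
| time |  | 3.0 min |

amber run (percent of the electrophile charged)

| time / s | electrophile / % | target / % |
|---|---|---|
| 15.0 | 17.8 | 73.9 |
| 30.0 | 7.1 | 75.4 |
| 50.0 | 5.6 | 75.4 |
| 60.0 | 5.1 | 73.7 |
| 80.0 | 4.0 | 74.3 |
| 90.0 | 5.2 | 74.1 |

(standard deviation of a reading: 1 percentage point)

- for acid set free the crystals are counted in
- as a solid, counted per litre of solution: crystals
- candidate steps: nucleophile + target -> over-reaction product; electrophile + nucleophile -> acid set free + target; nucleophile + acid set free <-> protonated nucleophile; acid set free + free base <-> salt of the base; crystals <-> acid set free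
- the earlier runs do not show how much of nucleophile is bound; that part of a forecast is a guess

1. part of the electrophile that has reacted at 3.0 min
2. share of the unused nucleophile that is free and not bound as protonated nucleophile, at 3.0 min

Each protonated nucleophile can give up one nucleophile, each electrophile that reacts takes one, and each over-reaction takes a second. So the amber flask, which is the flask asked about, works under a stoichiometric balance: its nucleophile budget, charged [protonated nucleophile] over charged [electrophile], is 1.20.

I read the table column against column. Whatever has reacted and isn't target has over-reacted, so a row's use of the budget is two for each electrophile reacted, minus one for each target standing. In the amber run at 15.0 s this use is 0.905, and at 90.0 s it is 1.15, while the target column goes from 73.9% to 74.1%.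

That last reading, with its scatter of 1 percentage point, leaves a small correction of 0.0450. With the target column flat, I let each further electrophile cost two, so the remainder lifts the reacted share by 2.25%. My reckoning for the amber flask is 97.0%: if nucleophile goes to these two uses and its budget is used up, the reacted share is the mean of budget and target share. The readings don't show how much nucleophile is bound, so the free share stays a guess for me.

The forecast gives 96% reacted, below my figure, and 60% free, holding that “the stall is mainly nucleophile exhaustion”.

The flask gives 96.5% reacted and 36.3% free, the latter below the forecast.

    nucleophile + target → over-reaction product (k = 0.253 /M/s)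
    electrophile + nucleophile → acid set free + target (k = 2.22 /M/s)
    nucleophile + acid set free ⇌ protonated nucleophile, settled at all times (K = 438 /M)
    acid set free + free base ⇌ salt of the base (K = 40000 /M, k = 16.1 /M/s)
    crystals ⇌ acid set free, rate k5*(cs5 - [acid set free]) while solid is left; crystals form when [acid set free] > cs5 (solubility = 4.00 mM, k = 18.6 /s)

At 0.0385 min the half-life of nucleophile by coupling with electrophile is 1.5 s, shorter than the 0.51 min by attack on target. At 3.00 min the flask holds target at 73.1% against over-reaction product at 23.4%, with [nucleophile] at 1.42 × 10⁻⁴ M, and the mean of budget and target share is 96.5%. A neighbouring flask with 0.22 M of protonated nucleophile has a budget of 0.733 and, at 3.00 min, target at 63.2%, so the mean is 68.2%, and that flask stands then at 68.3% reacted.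

The data are simulated with constants of no real substance; noise was put on by code.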